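## Structural features

The target is a 3,8''-linked biflavanone. Each half is a chroman-4-one: a phloroglucinol-type benzene ring (A above, A'' below) fused to a dihydropyranone (C, C'') that carries an aryl ring at C2 (catechol ring B above, 4-hydroxyphenyl ring B'' below). The halves are joined by one C–C bond from the sp3 carbon C3 of the upper pyranone to the aromatic carbon C8'' of ring A'', a position flanked by C8a'' (bearing O1'') and C7'' (bearing a hydroxyl). There are three stereocentres: C2 (R) and C3 (S) are neighbours in ring C with the two aryl groups trans, and C2'' (S) stands alone in ring C''. C2 and C2'' have the same substituent ranking but opposite descriptors, so the two O1–C2 bonds must be formed with opposite facial sense. All three centres are labile: under base either pyranone can open by retro-oxa-Michael elimination to a 2'-hydroxychalcone, and C3 is also enolizable. The seven free phenols, one catechol among them, are sensitive to oxidation. The real difficulty is the congested bond between a tertiary carbon and a fully substituted electron-rich arene, together with the late, independent setting of C2/C3 and C2'' without reopening a ring already closed. The key step uses ring A of the upper unit: O1 sits on C8a, the C4 carbonyl carbon on the adjacent C4a and the C5 oxygen on the next carbon, which is the pattern a 3-alkoxyaryne gives when an oxygen nucleophile and an acyl group add across its triple bond.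

## Logic of the disconnections

24 to 23. The seven phenolic O–H bonds are traced back to O–benzyl bonds. The polyphenol cannot be carried through base and fluoride steps, and benzyl ethers come off under neutral hydrogenolysis that leaves the base-labile centres alone. The forward step must stop before the cyclic benzylic C2–O1 and C2''–O1'' bonds or the ketones are reduced.

23 to 22. The O1''–C2'' bond of the lower pyranone is cut (retro-oxa-Michael). This removes C2'' and turns the lower unit into a planar enone. The forward step needs a catalyst that adds the phenol to one face of the enone (2''S) without reopening the upper ring.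

22 to 21. The free O1'' hydroxyl is traced back to its methoxymethyl ether. This gate keeps the lower phenol silent while the upper ring is closed with the opposite facial sense. Removal must be mild enough in acid not to close the lower enone without control.

21 to 20. The O1–C2 bond of the upper pyranone is cut, removing C2 and C3 together. The forward step must set C2 (R) by catalyst control on a hindered, trisubstituted enone; C3 follows by equilibration to the trans isomer.

20 to 18 and 19. The C2''=C3'' double bond of the lower enone is cut (aldol retron). This detaches ring B'' and leaves a methyl ketone. The forward condensation must run in the presence of the upper hydroxy-enone, which strong base holds as its open phenoxide.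

18 to 16 (through 17) and 7. The bonds O1–C8a and C4–C4a are cut together. Ring A is held only by these two adjacent bonds, so it leaves as an aryne equivalent and the rest becomes a carboxylic acid that already contains C2, C3, C4 and all of ring A''. The hindered C3–C8'' bond is thus present before the key step as an sp2–sp2 bond. The forward step demands regioselective addition to the aryne, acyl transfer faster than protonation, and survival of the acetyl, acetal and benzyl groups.

16 to 13 and 14. The C2=C3 double bond is cut (Perkin retron), splitting off ring B. The forward step must give the E acid and leave the methyl ketone alone.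

13 to 12 to 11. The carboxyl group is traced through the aldehyde to a terminal alkene with one more carbon. The forward cleavage must spare the electron-rich ring.

11 to 10 to 9 to 8. The acetal O–C bond is cut first. The C8''–CH2 bond is then traced by a [3,3] shift to an O-allyl bond, and that ether to the phenol. The carbon substituent is thereby delivered intramolecularly to the only free ortho position, so regiochemistry is not in question.

7 to 5 to 2 to 1. The O–S bond of the triflate, the C–Si bond and the carbamate are removed in turn. The carbamate is needed only to direct silicon to the carbon between two oxygens; the forward lithiation must be faster than attack on the benzyl ethers.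

## Other disconnections considered

Alternative 1: The cut is O1''–C2'' of the lower pyranone, made last by an enzyme. In the forward sense the open-chain chalcone A1 (upper unit complete, 6'-oxygen capped as a MOM ether so that only the 2'-hydroxyl next to the linkage can add) would be cyclized by a chalcone isomerase to A2, and acid would then remove the MOM group.
- In its favour: such isomerases deliver the (2S) sense that C2'' needs; near-neutral buffer would not disturb C2/C3; free phenols are tolerated.
- Against it here: the substrate is far from the natural one, with a whole flavanone beside the reacting hydroxyl and the second ortho hydroxyl capped, so acceptance by a narrow active site is doubtful. A free-phenol 2'-hydroxychalcone can also close spontaneously in buffer. The benzyl scheme could not be kept, because hydrogenolysis before the enzymatic step would saturate the enone.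
- Comparison: on fidelity of C2'' alone the enzyme, if it accepts A1, would be the better of the two. It addresses only one bond and one centre, so the C3–C8'' bond, ring A and C2/C3 must still come from elsewhere, and the aryne insertion would serve equally. Step count is about equal; predictability and protecting-group economy favour the chosen plan.

Alternative 2: The cut is through ring A'' (C8''–C8a'', C6''–C7'', with C4a''–C8a'' formed in the final electrocyclization). In the forward sense A3 and the siloxyalkyne A4 are heated: A3 opens to a vinylketene, adds to A4 by [2+2], and ring opening, six-electron closure and tautomerization give the phenol A5.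
- In its favour: regiochemistry is fixed by the connectivity of the pericyclic cascade and needs no directing effect, which is better than the aryne on this point. The congested bond exists beforehand as a bond to an alkyne carbon. The side-chain centres come from acyclic, reagent-controlled chemistry, which is equal or better as an origin of C2 than a hindered oxa-Michael addition. The three oxygens of A5 are differentiated.
- Against it here: A5 is far from the target. C4a'' is unsubstituted and competes with the equally free C6'' in any later acylation. C4'', C3'', C2'', ring B'' and all of ring A are still missing. The 5''-ethyl ether needs a Lewis acid to cleave. The silyloxy-bearing carbon of A5 is (S) whereas C2 of the target is (R) with the same ranking, so that oxygen cannot become O1 with retention: the closure must invert this centre, or the antipodal side chain must be made. C3 would in any case be adjusted by equilibration to the trans isomer once C4 is a ketone.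
- Comparison: the mechanism is as well founded as that of the chosen plan, but step economy is clearly worse, since A4 alone needs a long sequence and ring A still needs an acylation of the kind the chosen key step performs.

Alternative 3: The cut is C4a''–C5'', ring A'' being grown on a preformed (S)-dihydropyranone. In the forward sense heating A6 expels acetone from the dioxinone; the acylketene is attacked by the enol-ether carbon C4a'' in a six-membered closure, and tautomerization gives the phloroglucinol ring of A7.
- In its favour: C2'' is set early on a small ring by dependable chemistry, which is better than the catalyst-controlled closure of step 14. There is no ambiguity between O1'' and the 5''-oxygen, which is better than a protecting-group gate. Conditions are neutral.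
- Against it here: A6 is hard to assemble, being a methine that carries the dihydropyranone, the dioxinone and the branched side chain. The heat needed may reopen the dihydropyranone by β-elimination. Ring A and C4 of the upper unit are absent, as in alternative 2. The side chain has the same (S) carbinol. The free 5'',7''-diol must be protected again.
- Comparison: mechanistically equal, stronger on C2'', weaker on convergence and step count. It could be combined with the aryne insertion for the upper ring, the part it leaves open.

Key step: step 10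

Assumption: the benzyl ethers 1, 8, 14 and 19 are bought as such; starting from phloroglucinol, 2,4,6-trihydroxyacetophenone, 3,4-dihydroxybenzaldehyde and 4-hydroxybenzaldehyde would add one O-benzylation per branch.
Assumption: the sense of induction of the two thiourea catalysts is to be established on first use in each ring closure, and each step is written for the one that delivers its product.

## Route

Step 1
Reactants: 1 3,5-bis(benzyloxy)phenol
Product: 2 3,5-bis(benzyloxy)phenyl N-isopropylcarbamate
Conditions: i-PrNCO, Et3N (cat.), CH2Cl2, rt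
Reagents that add atoms: isopropyl isocyanate, CC(C)N=C=O
Why: Base-catalysed addition of the phenol to the isocyanate (carbamoylation) should be clean; the N-monoalkyl carbamate directs ortho-lithiation and can later be removed under mild, non-hydrolytic conditions.

Step 2
Reactants: 2 3,5-bis(benzyloxy)phenyl N-isopropylcarbamate
Product: 5 3,5-bis(benzyloxy)-2-(trimethylsilyl)phenyl N-isopropylcarbamate, via N-TBS carbamate 3 (not isolated), via N-TBS 2-silyl carbamate 4 (not isolated)
Conditions: TBSOTf, TMEDA, Et2O, 0 °C to rt; n-BuLi, TMEDA, −78 °C; TMSCl, −78 °C to rt; aq. NaHSO4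
Reagents that add atoms: chlorotrimethylsilane, C[Si](C)(C)Cl; tert-butyldimethylsilyl triflate, CC(C)(C)[Si](C)(C)OS(=O)(=O)C(F)(F)F (its atoms stay only in 3 and 4)
Why: Directed ortho-metalation: the NH is capped as 3, n-BuLi/TMEDA lithiates ortho to the carbamate, TMSCl gives 4, and the labile N–Si bond is cleaved in the acidic work-up. Both ortho positions are equivalent by symmetry and each lies between the carbamate and a benzyloxy group, so silicon can only enter at C2; the position between the two benzyloxy groups has the weaker directing pair.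

Step 3
Reactants: 5 3,5-bis(benzyloxy)-2-(trimethylsilyl)phenyl N-isopropylcarbamate
Product: 7 3,5-bis(benzyloxy)-2-(trimethylsilyl)phenyl trifluoromethanesulfonate, via 2-silylphenol 6 (not isolated)
Conditions: Et2NH, DBU, MeCN, 40 °C; then PhNTf2, rt
Reagents that add atoms: N-phenylbis(trifluoromethanesulfonimide), O=S(=O)(N(c1ccccc1)S(=O)(=O)C(F)(F)F)C(F)(F)F
Why: DBU induces E1cB loss of isopropyl isocyanate from the carbamate (trapped by Et2NH as a urea), and the phenoxide 6 is O-triflated in the same flask; this is the usual one-flask end of the carbamate route to ortho-silylaryl triflates and avoids isolating the desilylation-prone phenol.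

Step 4
Reactants: 8 1-[2,4-bis(benzyloxy)-6-hydroxyphenyl]ethan-1-one
Product: 9 1-[2-(allyloxy)-4,6-bis(benzyloxy)phenyl]ethan-1-one
Conditions: allyl bromide, K2CO3, DMF, 60 °C
Reagents that add atoms: allyl bromide, C=CCBr
Why: Williamson etherification of the hydrogen-bonded hydroxyl, the only free phenol; K2CO3 in warm DMF is sufficient and does not touch the methyl ketone.

Step 5
Reactants: 9 1-[2-(allyloxy)-4,6-bis(benzyloxy)phenyl]ethan-1-one
Product: 10 1-[3-allyl-4,6-bis(benzyloxy)-2-hydroxyphenyl]ethan-1-one
Conditions: PhNEt2, 195 °C
Reagents that add atoms: none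
Why: Aromatic Claisen rearrangement ([3,3] shift, then tautomerization): one ortho position of the allyl ether carries the acetyl group, so the allyl group can only migrate to C3, the carbon that becomes C8''; the hindered aryl–carbon bond is thus made intramolecularly.

Step 6
Reactants: 10 1-[3-allyl-4,6-bis(benzyloxy)-2-hydroxyphenyl]ethan-1-one
Product: 11 1-[3-allyl-4,6-bis(benzyloxy)-2-(methoxymethoxy)phenyl]ethan-1-one
Conditions: NaH, DMF, 0 °C; MOMCl, 0 °C to rt
Reagents that add atoms: chloromethyl methyl ether, COCCl
Why: O-Alkylation of the sodium phenoxide (acetal protection); one equivalent of NaH takes the chelated phenol in preference to the methyl ketone. The MOM ether masks the future O1'' through the fluoride and hydroxide steps and is later removed by mild acid, orthogonally to the benzyl ethers.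

Step 7
Reactants: 11 1-[3-allyl-4,6-bis(benzyloxy)-2-(methoxymethoxy)phenyl]ethan-1-one
Product: 12 2-[3-acetyl-4,6-bis(benzyloxy)-2-(methoxymethoxy)phenyl]acetaldehyde
Conditions: OsO4 (cat.), NaIO4, 2,6-lutidine, dioxane/H2O (3:1), rt
Reagents that add atoms: osmium tetroxide, O=[Os](=O)(=O)=O (delivers the oxygen; regenerated by sodium periodate, [Na+].[O-]I(=O)(=O)=O)
Why: Lemieux–Johnson cleavage (catalytic dihydroxylation, periodate scission of the diol); only the terminal alkene reacts, whereas RuO4 or ozone could degrade the electron-rich ring, and 2,6-lutidine suppresses over-oxidation. The arylacetaldehyde is used at once.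

Step 8
Reactants: 12 2-[3-acetyl-4,6-bis(benzyloxy)-2-(methoxymethoxy)phenyl]acetaldehyde
Product: 13 2-[3-acetyl-4,6-bis(benzyloxy)-2-(methoxymethoxy)phenyl]acetic acid
Conditions: NaClO2, NaH2PO4, 2-methyl-2-butene, t-BuOH/H2O, 0 °C to rt
Reagents that add atoms: sodium chlorite, [Na+].[O-]Cl=O
Why: Pinnick oxidation of the aldehyde to the acid; the large excess of 2-methyl-2-butene removes HOCl before it can chlorinate the activated ring position, and the ketone, acetal and benzyl ethers are inert.

Step 9
Reactants: 13 2-[3-acetyl-4,6-bis(benzyloxy)-2-(methoxymethoxy)phenyl]acetic acid; 14 3,4-bis(benzyloxy)benzaldehyde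
Product: 16 (E)-2-[3-acetyl-4,6-bis(benzyloxy)-2-(methoxymethoxy)phenyl]-3-[3,4-bis(benzyloxy)phenyl]acrylic acid, via mixed acetic anhydride 15 (not isolated)
Conditions: Ac2O, Et3N, 110 °C; then H2O, THF, 60 °C; aq. citric acid
Reagents that add atoms: water, O (hydrolysis of 15 on work-up; acetic anhydride, CC(=O)OC(C)=O, leaves atoms only in 15)
Why: Perkin condensation (Oglialoro variant for arylacetic acids): the mixed anhydride of 13 is enolized by Et3N at its doubly activated CH2, adds to 14, and acetate is eliminated; the isomer with the carboxyl trans to the new aryl group (E) is the usual major product. The methyl ketone is far less acidic than the anhydride CH2 and is shielded by two ortho substituents, and the buffered basic medium protects the MOM ether.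

Step 10
Reactants: 16 (E)-2-[3-acetyl-4,6-bis(benzyloxy)-2-(methoxymethoxy)phenyl]-3-[3,4-bis(benzyloxy)phenyl]acrylic acid; 7 3,5-bis(benzyloxy)-2-(trimethylsilyl)phenyl trifluoromethanesulfonate
Product: 18 (E)-2-[3-acetyl-4,6-bis(benzyloxy)-2-(methoxymethoxy)phenyl]-1-[2,4-bis(benzyloxy)-6-hydroxyphenyl]-3-[3,4-bis(benzyloxy)phenyl]prop-2-en-1-one, via cesium carboxylate 17 (not isolated)
Conditions: Cs2CO3 (0.5 equiv), MeOH, rt, evaporate and dry; 7 (1.3 equiv, in portions), CsF (4 equiv), THF, 110–125 °C (pressure vessel); AcOH, 0 °C
Reagents that add atoms: none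
Why: Fluoride removes the silyl group of 7 and triflate leaves, giving 3,5-bis(benzyloxy)benzyne; the carboxylate oxygen of 17 adds to the aryne carbon remote from the flanking benzyloxy group, so the aryl anion arises next to that inductively withdrawing oxygen. The anion attacks its own ester carbonyl through a transient four-membered alkoxide, which opens to the ortho-acyl phenoxide, so that the acid C–O bond is replaced by O1–C8a and C4–C4a. The closest known reaction type is the fluoride-induced insertion of arynes into the C–O bond of carboxylic acids, which gives ortho-hydroxyaryl ketones. No ring of the target closes and no stereocentre forms; the four-membered ring is only an intermediate. The selectivity needed is regiochemical (acyl group on the carbon between the new phenol and the C5 oxygen) and is secured by the 3-benzyloxy group of the aryne, the 5-benzyloxy group being too remote to override it. Using the dried cesium salt without a proton donor means the aryl anion cannot be quenched to the simple aryl ester, and the product stays as its phenoxide, which is more stable than the enolate a ring closure onto the enone would give, so the chalcone should stay open until the cold quench. The acetyl group is flanked by two ortho substituents and CsF in THF is a weak base towards it; the MOM and benzyl ethers are inert to fluoride.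

Step 11
Reactants: 18 (E)-2-[3-acetyl-4,6-bis(benzyloxy)-2-(methoxymethoxy)phenyl]-1-[2,4-bis(benzyloxy)-6-hydroxyphenyl]-3-[3,4-bis(benzyloxy)phenyl]prop-2-en-1-one; 19 4-(benzyloxy)benzaldehyde
Product: 20 (E)-1-[2,4-bis(benzyloxy)-6-hydroxyphenyl]-2-{4,6-bis(benzyloxy)-3-[(E)-3-(4-benzyloxyphenyl)prop-2-enoyl]-2-(methoxymethoxy)phenyl}-3-[3,4-bis(benzyloxy)phenyl]prop-2-en-1-one
Conditions: KOH (50% aq.), EtOH/THF, 0 °C to rt; 1 M HCl to pH 5, 0 °C
Reagents that add atoms: none
Why: Claisen–Schmidt condensation: only the acetyl group is enolizable and 19 cannot enolize, so the (E)-enone of the lower unit forms after dehydration. In ethanolic hydroxide the upper unit exists as its open 2'-phenoxide, which is more stable than the C3 enolate of a closed ring, so no stereocentre forms and any upper-ring flavanone carried over from step 10 is reopened by E1cB elimination; cold, brief acidification returns the neutral bis-chalcone.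

Step 12
Reactants: 20 (E)-1-[2,4-bis(benzyloxy)-6-hydroxyphenyl]-2-{4,6-bis(benzyloxy)-3-[(E)-3-(4-benzyloxyphenyl)prop-2-enoyl]-2-(methoxymethoxy)phenyl}-3-[3,4-bis(benzyloxy)phenyl]prop-2-en-1-one
Product: 21 (2R,3S)-5,7-bis(benzyloxy)-2-[3,4-bis(benzyloxy)phenyl]-3-{4,6-bis(benzyloxy)-3-[(E)-3-(4-benzyloxyphenyl)prop-2-enoyl]-2-(methoxymethoxy)phenyl}chroman-4-one
Conditions: N-[3,5-bis(trifluoromethyl)phenyl]thiourea of 9-amino-9-deoxy-epi-quinidine or -epi-quinine (C29H28F6N4OS, 10 mol%, pseudoenantiomer giving the (2R) product), toluene, 0 °C to rt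
Reagents that add atoms: none
Why: Catalytic asymmetric intramolecular oxa-Michael addition (6-endo-trig): the quinuclidine nitrogen deprotonates the 2'-hydroxyl while the thiourea binds the enone carbonyl, and the catalyst decides the face of C2 that O1 attacks, giving (2R). C3 is set on protonation of the enolate and equilibrates through the enol under the same amine to the trans-2,3-diaryl isomer (both aryl groups equatorial), which is (3S). The lower enone cannot cyclize because its phenol is a MOM ether.

Step 13
Reactants: 21 (2R,3S)-5,7-bis(benzyloxy)-2-[3,4-bis(benzyloxy)phenyl]-3-{4,6-bis(benzyloxy)-3-[(E)-3-(4-benzyloxyphenyl)prop-2-enoyl]-2-(methoxymethoxy)phenyl}chroman-4-one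
Product: 22 (2R,3S)-5,7-bis(benzyloxy)-2-[3,4-bis(benzyloxy)phenyl]-3-{4,6-bis(benzyloxy)-3-[(E)-3-(4-benzyloxyphenyl)prop-2-enoyl]-2-hydroxyphenyl}chroman-4-one
Conditions: HCl (2 M in MeOH), THF, 0 °C to rt
Reagents that add atoms: none
Why: Acid-catalysed methanolysis of the MOM acetal, eased by the neighbouring carbonyl; benzyl ethers and the flavanone are stable to dilute acid at this temperature, the upper stereocentres see no base, and the short, cool treatment should keep acid-catalysed racemic closure of the lower chalcone negligible.

Step 14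
Reactants: 22 (2R,3S)-5,7-bis(benzyloxy)-2-[3,4-bis(benzyloxy)phenyl]-3-{4,6-bis(benzyloxy)-3-[(E)-3-(4-benzyloxyphenyl)prop-2-enoyl]-2-hydroxyphenyl}chroman-4-one
Product: 23 (2R,3S)-5,7-bis(benzyloxy)-2-[3,4-bis(benzyloxy)phenyl]-3-[(2S)-5,7-bis(benzyloxy)-2-(4-benzyloxyphenyl)-4-oxochroman-8-yl]chroman-4-one
Conditions: N-[3,5-bis(trifluoromethyl)phenyl]thiourea of 9-amino-9-deoxy-epi-quinidine or -epi-quinine (C29H28F6N4OS, 10 mol%, pseudoenantiomer giving the (2''S) product), toluene, 0 °C
Reagents that add atoms: none
Why: Second asymmetric oxa-Michael addition (6-endo-trig) with the catalyst chosen afresh, because C2'' requires the facial sense opposite to that of C2; the new centre (2''S) is set by the catalyst, the existing centres being remote across the C3–C8'' bond. Low temperature and work-up at full conversion limit amine-induced reopening of the upper ring.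

Step 15
Reactants: 23 (2R,3S)-5,7-bis(benzyloxy)-2-[3,4-bis(benzyloxy)phenyl]-3-[(2S)-5,7-bis(benzyloxy)-2-(4-benzyloxyphenyl)-4-oxochroman-8-yl]chroman-4-one
Product: 24 (2R,3S)-2-(3,4-dihydroxyphenyl)-5,7-dihydroxy-3-[(2S)-5,7-dihydroxy-2-(4-hydroxyphenyl)-4-oxochroman-8-yl]chroman-4-one
Conditions: H2 (1 atm), Pd/C (10 wt%), EtOAc/MeOH, rt
Reagents that add atoms: none
Why: Hydrogenolysis of the seven benzyl ethers over Pd/C under neutral conditions; the enolizable and base-labile stereocentres are untouched, and stopping at the calculated hydrogen uptake should spare the cyclic benzylic C2–O1 and C2''–O1'' bonds and the two ketones.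

## Compound list

1 | 3,5-bis(benzyloxy)phenol | Oc1cc(OCc2ccccc2)cc(OCc2ccccc2)c1 | starting material
2 | 3,5-bis(benzyloxy)phenyl N-isopropylcarbamate | CC(C)NC(=O)Oc1cc(OCc2ccccc2)cc(OCc2ccccc2)c1 | intermediate
3 | 3,5-bis(benzyloxy)phenyl N-(tert-butyldimethylsilyl)-N-isopropylcarbamate | CC(C)N([Si](C)(C)C(C)(C)C)C(=O)Oc1cc(OCc2ccccc2)cc(OCc2ccccc2)c1 | intermediate (not isolated)
4 | 3,5-bis(benzyloxy)-2-(trimethylsilyl)phenyl N-(tert-butyldimethylsilyl)-N-isopropylcarbamate | CC(C)N([Si](C)(C)C(C)(C)C)C(=O)Oc1cc(OCc2ccccc2)cc(OCc2ccccc2)c1[Si](C)(C)C | intermediate (not isolated)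
5 | 3,5-bis(benzyloxy)-2-(trimethylsilyl)phenyl N-isopropylcarbamate | CC(C)NC(=O)Oc1cc(OCc2ccccc2)cc(OCc2ccccc2)c1[Si](C)(C)C | intermediate
6 | 3,5-bis(benzyloxy)-2-(trimethylsilyl)phenol | Oc1cc(OCc2ccccc2)cc(OCc2ccccc2)c1[Si](C)(C)C | intermediate (not isolated)
7 | 3,5-bis(benzyloxy)-2-(trimethylsilyl)phenyl trifluoromethanesulfonate | C[Si](C)(C)c1c(OS(=O)(=O)C(F)(F)F)cc(OCc2ccccc2)cc1OCc1ccccc1 | intermediate
8 | 1-[2,4-bis(benzyloxy)-6-hydroxyphenyl]ethan-1-one | CC(=O)c1c(O)cc(OCc2ccccc2)cc1OCc1ccccc1 | starting material
9 | 1-[2-(allyloxy)-4,6-bis(benzyloxy)phenyl]ethan-1-one | CC(=O)c1c(OCC=C)cc(OCc2ccccc2)cc1OCc1ccccc1 | intermediate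
10 | 1-[3-allyl-4,6-bis(benzyloxy)-2-hydroxyphenyl]ethan-1-one | CC(=O)c1c(O)c(CC=C)c(OCc2ccccc2)cc1OCc1ccccc1 | intermediate
11 | 1-[3-allyl-4,6-bis(benzyloxy)-2-(methoxymethoxy)phenyl]ethan-1-one | CC(=O)c1c(OCOC)c(CC=C)c(OCc2ccccc2)cc1OCc1ccccc1 | intermediate
12 | 2-[3-acetyl-4,6-bis(benzyloxy)-2-(methoxymethoxy)phenyl]acetaldehyde | CC(=O)c1c(OCOC)c(CC=O)c(OCc2ccccc2)cc1OCc1ccccc1 | intermediate
13 | 2-[3-acetyl-4,6-bis(benzyloxy)-2-(methoxymethoxy)phenyl]acetic acid | CC(=O)c1c(OCOC)c(CC(=O)O)c(OCc2ccccc2)cc1OCc1ccccc1 | intermediate
14 | 3,4-bis(benzyloxy)benzaldehyde | O=Cc1ccc(OCc2ccccc2)c(OCc2ccccc2)c1 | starting material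
15 | acetic (E)-2-[3-acetyl-4,6-bis(benzyloxy)-2-(methoxymethoxy)phenyl]-3-[3,4-bis(benzyloxy)phenyl]acrylic anhydride | CC(=O)OC(=O)/C(c1c(OCOC)c(C(C)=O)c(OCc2ccccc2)cc1OCc1ccccc1)=C/c1ccc(OCc2ccccc2)c(OCc2ccccc2)c1 | intermediate (not isolated)
16 | (E)-2-[3-acetyl-4,6-bis(benzyloxy)-2-(methoxymethoxy)phenyl]-3-[3,4-bis(benzyloxy)phenyl]acrylic acid | OC(=O)/C(c1c(OCOC)c(C(C)=O)c(OCc2ccccc2)cc1OCc1ccccc1)=C/c1ccc(OCc2ccccc2)c(OCc2ccccc2)c1 | intermediate
17 | cesium (E)-2-[3-acetyl-4,6-bis(benzyloxy)-2-(methoxymethoxy)phenyl]-3-[3,4-bis(benzyloxy)phenyl]acrylate | [Cs+].[O-]C(=O)/C(c1c(OCOC)c(C(C)=O)c(OCc2ccccc2)cc1OCc1ccccc1)=C/c1ccc(OCc2ccccc2)c(OCc2ccccc2)c1 | intermediate (not isolated)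
18 | (E)-2-[3-acetyl-4,6-bis(benzyloxy)-2-(methoxymethoxy)phenyl]-1-[2,4-bis(benzyloxy)-6-hydroxyphenyl]-3-[3,4-bis(benzyloxy)phenyl]prop-2-en-1-one | O=C(c1c(O)cc(OCc2ccccc2)cc1OCc1ccccc1)/C(c1c(OCOC)c(C(C)=O)c(OCc2ccccc2)cc1OCc1ccccc1)=C/c1ccc(OCc2ccccc2)c(OCc2ccccc2)c1 | intermediate
19 | 4-(benzyloxy)benzaldehyde | O=Cc1ccc(OCc2ccccc2)cc1 | starting material
20 | (E)-1-[2,4-bis(benzyloxy)-6-hydroxyphenyl]-2-{4,6-bis(benzyloxy)-3-[(E)-3-(4-benzyloxyphenyl)prop-2-enoyl]-2-(methoxymethoxy)phenyl}-3-[3,4-bis(benzyloxy)phenyl]prop-2-en-1-one | O=C(c1c(O)cc(OCc2ccccc2)cc1OCc1ccccc1)/C(c1c(OCOC)c(C(=O)/C=C/c2ccc(OCc3ccccc3)cc2)c(OCc2ccccc2)cc1OCc1ccccc1)=C/c1ccc(OCc2ccccc2)c(OCc2ccccc2)c1 | intermediate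
21 | (2R,3S)-5,7-bis(benzyloxy)-2-[3,4-bis(benzyloxy)phenyl]-3-{4,6-bis(benzyloxy)-3-[(E)-3-(4-benzyloxyphenyl)prop-2-enoyl]-2-(methoxymethoxy)phenyl}chroman-4-one | O=C(/C=C/c1ccc(OCc2ccccc2)cc1)c1c(OCc2ccccc2)cc(OCc2ccccc2)c([C@@H]2C(=O)c3c(OCc4ccccc4)cc(OCc4ccccc4)cc3O[C@H]2c2ccc(OCc3ccccc3)c(OCc3ccccc3)c2)c1OCOC | intermediate
22 | (2R,3S)-5,7-bis(benzyloxy)-2-[3,4-bis(benzyloxy)phenyl]-3-{4,6-bis(benzyloxy)-3-[(E)-3-(4-benzyloxyphenyl)prop-2-enoyl]-2-hydroxyphenyl}chroman-4-one | O=C(/C=C/c1ccc(OCc2ccccc2)cc1)c1c(OCc2ccccc2)cc(OCc2ccccc2)c([C@@H]2C(=O)c3c(OCc4ccccc4)cc(OCc4ccccc4)cc3O[C@H]2c2ccc(OCc3ccccc3)c(OCc3ccccc3)c2)c1O | intermediate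
23 | (2R,3S)-5,7-bis(benzyloxy)-2-[3,4-bis(benzyloxy)phenyl]-3-[(2S)-5,7-bis(benzyloxy)-2-(4-benzyloxyphenyl)-4-oxochroman-8-yl]chroman-4-one | O=C1C[C@@H](c2ccc(OCc3ccccc3)cc2)Oc2c1c(OCc1ccccc1)cc(OCc1ccccc1)c2[C@@H]1C(=O)c2c(OCc3ccccc3)cc(OCc3ccccc3)cc2O[C@H]1c1ccc(OCc2ccccc2)c(OCc2ccccc2)c1 | intermediate
24 | (2R,3S)-2-(3,4-dihydroxyphenyl)-5,7-dihydroxy-3-[(2S)-5,7-dihydroxy-2-(4-hydroxyphenyl)-4-oxochroman-8-yl]chroman-4-one | O=C1C[C@@H](c2ccc(O)cc2)Oc2c1c(O)cc(O)c2[C@@H]1C(=O)c2c(O)cc(O)cc2O[C@H]1c1ccc(O)c(O)c1 | target

## Step count and least certain steps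

Total step count: 15 (three to 7, six to 16, then six from the key step to 24). Longest linear sequence: 12 steps (8 to 24, steps 4 to 15).

Step 10 (key step). Most likely to go wrong:
- protonation of the aryl anion before acyl transfer, which stops the sequence at the simple aryl ester;
- O-arylation of the product phenoxide by a second aryne;
- fluoride-induced enolization of the acetyl group followed by arylation;
- premature, uncontrolled closure of the upper ring at high temperature (harmless for the route, since step 11 reopens it, but it lowers the isolated amount of 18).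

Fallback, setting out from 16 and 1 and returning at 18: the same ortho-metalated aryl ester is generated by halogen–lithium exchange instead of aryne addition. Ortho-selective bromination of 1 (NBS, i-Pr2NH cat., CH2Cl2) should give 2-bromo-3,5-bis(benzyloxy)phenol F1. Carbodiimide coupling with 16 (N-ethyl-N'-(3-dimethylaminopropyl)carbodiimide hydrochloride, DMAP) gives the aryl ester F2. LiN(SiMe3)2 (1 equiv, −78 °C) holds the acetyl group as its enolate, and n-BuLi at −100 °C then effects bromine–lithium exchange and the 1,3 O-to-C acyl shift (anionic Fries rearrangement). An acidic quench gives 18.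

Step 12. Most likely to go wrong:
- poor facial selectivity, because the enone is trisubstituted and carries a doubly ortho-substituted aryl group at the α-carbon;
- E/Z isomerization of this enone during step 11, which would feed the catalyst two substrates of opposite sense;
- slow turnover, allowing uncatalysed background closure.

Fallback, setting out from 20 and returning at 21: the ring is closed without a chiral catalyst (NaOAc, EtOH, 50 °C) to the racemic trans-flavanone, and 21 is separated from its enantiomer, the (2S,3R)-flavanone F3, by preparative chromatography on a chiral stationary phase. F3 is recycled to 20 by ring opening in ethanolic KOH.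

Step 14. Most likely to go wrong:
- low diastereoselectivity if the catalyst is mismatched with the existing centres or the hindered phenol next to C8'' reacts slowly;
- amine-induced reopening of the upper ring, which would erode C2/C3;
- partial acid-catalysed closure already in step 13.

Fallback, setting out from 22 and returning at 23: closure without a chiral catalyst (NaOAc, EtOH) gives 23 together with its C2'' epimer, the (2R,3S,2''R)-hepta-O-benzyl biflavanone F4. The two are diastereomers and should be separable by ordinary chromatography or crystallization.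

Step 9. Most likely to go wrong:
- sluggish condensation, because the arylacetic acid is substituted at both ortho positions;
- loss of the MOM group to hot acetic acid;
- competing enolization of the methyl ketone.

Fallback, setting out from 12 (with 14) and returning at 16: amine-catalysed cross-aldol condensation of the arylacetaldehyde 12 with 14 (pyrrolidine, AcOH cat., toluene, 50 °C), in which only the aldehyde forms an enamine, gives (E)-2-[3-acetyl-4,6-bis(benzyloxy)-2-(methoxymethoxy)phenyl]-3-[3,4-bis(benzyloxy)phenyl]prop-2-enal F5. Pinnick oxidation (NaClO2, NaH2PO4, 2-methyl-2-butene) then gives 16 without passing through 13.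

Step 2. Most likely to go wrong:
- benzylic deprotonation of a benzyl ether by n-BuLi/TMEDA, with Wittig rearrangement;
- lithiation between the two benzyloxy groups, competing with the carbamate-directed site.

Fallback, setting out from 1 and returning at 7: ortho-bromination of 1 as above gives 2-bromo-3,5-bis(benzyloxy)phenol F1. Silylation (hexamethyldisilazane, neat, 80 °C) gives [2-bromo-3,5-bis(benzyloxy)phenoxy]trimethylsilane F6. n-BuLi at −100 °C causes bromine–lithium exchange and a 1,3 O-to-C silyl shift (retro-Brook) to the lithium salt of 6, which is triflated with Tf2O to give 7.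

Step 15. Most likely to go wrong:
- over-reduction, that is hydrogenolysis of a cyclic benzylic C–O bond or reduction of a ketone;
- incomplete removal of seven benzyl groups as the partly deprotected material loses solubility.

Fallback, setting out from 23 and ending at 24: non-reductive debenzylation with BCl3 and pentamethylbenzene as cation scavenger (CH2Cl2, −78 °C). No new compound is formed.

## Further compounds

F1 | step 10 | 2-bromo-3,5-bis(benzyloxy)phenol | Oc1cc(OCc2ccccc2)cc(OCc2ccccc2)c1Br
F2 | step 10 | 2-bromo-3,5-bis(benzyloxy)phenyl (E)-2-[3-acetyl-4,6-bis(benzyloxy)-2-(methoxymethoxy)phenyl]-3-[3,4-bis(benzyloxy)phenyl]acrylate | O=C(Oc1cc(OCc2ccccc2)cc(OCc2ccccc2)c1Br)/C(c1c(OCOC)c(C(C)=O)c(OCc2ccccc2)cc1OCc1ccccc1)=C/c1ccc(OCc2ccccc2)c(OCc2ccccc2)c1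
F3 | step 12 | (2S,3R)-5,7-bis(benzyloxy)-2-[3,4-bis(benzyloxy)phenyl]-3-{4,6-bis(benzyloxy)-3-[(E)-3-(4-benzyloxyphenyl)prop-2-enoyl]-2-(methoxymethoxy)phenyl}chroman-4-one | O=C(/C=C/c1ccc(OCc2ccccc2)cc1)c1c(OCc2ccccc2)cc(OCc2ccccc2)c([C@H]2C(=O)c3c(OCc4ccccc4)cc(OCc4ccccc4)cc3O[C@@H]2c2ccc(OCc3ccccc3)c(OCc3ccccc3)c2)c1OCOC
F4 | step 14 | (2R,3S)-5,7-bis(benzyloxy)-2-[3,4-bis(benzyloxy)phenyl]-3-[(2R)-5,7-bis(benzyloxy)-2-(4-benzyloxyphenyl)-4-oxochroman-8-yl]chroman-4-one | O=C1C[C@H](c2ccc(OCc3ccccc3)cc2)Oc2c1c(OCc1ccccc1)cc(OCc1ccccc1)c2[C@@H]1C(=O)c2c(OCc3ccccc3)cc(OCc3ccccc3)cc2O[C@H]1c1ccc(OCc2ccccc2)c(OCc2ccccc2)c1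
F5 | step 9 | (E)-2-[3-acetyl-4,6-bis(benzyloxy)-2-(methoxymethoxy)phenyl]-3-[3,4-bis(benzyloxy)phenyl]prop-2-enal | O=C/C(c1c(OCOC)c(C(C)=O)c(OCc2ccccc2)cc1OCc1ccccc1)=C/c1ccc(OCc2ccccc2)c(OCc2ccccc2)c1
F6 | step 2 | [2-bromo-3,5-bis(benzyloxy)phenoxy]trimethylsilane | C[Si](C)(C)Oc1cc(OCc2ccccc2)cc(OCc2ccccc2)c1Br
F0 | step 15 | none | none
A1 | alternative 1 | (2R,3S)-2-(3,4-dihydroxyphenyl)-5,7-dihydroxy-3-{2,6-dihydroxy-3-[(E)-3-(4-hydroxyphenyl)prop-2-enoyl]-4-(methoxymethoxy)phenyl}chroman-4-one | O=C(/C=C/c1ccc(O)cc1)c1c(OCOC)cc(O)c([C@@H]2C(=O)c3c(O)cc(O)cc3O[C@H]2c2ccc(O)c(O)c2)c1O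
A2 | alternative 1 | (2R,3S)-2-(3,4-dihydroxyphenyl)-5,7-dihydroxy-3-[(2S)-7-hydroxy-2-(4-hydroxyphenyl)-5-(methoxymethoxy)-4-oxochroman-8-yl]chroman-4-one | O=C1C[C@@H](c2ccc(O)cc2)Oc2c1c(OCOC)cc(O)c2[C@@H]1C(=O)c2c(O)cc(O)cc2O[C@H]1c1ccc(O)c(O)c1
A3 | alternative 2 | 3-ethoxycyclobut-2-en-1-one | CCOC1=CC(=O)C1
A4 | alternative 2 | {[(3R,4S)-4-[3,4-bis(benzyloxy)phenyl]-4-[(tert-butyldimethylsilyl)oxy]-3-vinylbut-1-yn-1-yl]oxy}triisopropylsilane | CC(C)[Si](C(C)C)(C(C)C)OC#C[C@@H](C=C)[C@H](O[Si](C)(C)C(C)(C)C)c1ccc(OCc2ccccc2)c(OCc2ccccc2)c1
A5 | alternative 2 | 2-{(1S,2R)-1-[3,4-bis(benzyloxy)phenyl]-1-[(tert-butyldimethylsilyl)oxy]but-3-en-2-yl}-5-ethoxy-3-[(triisopropylsilyl)oxy]phenol | CCOc1cc(O)c([C@@H](C=C)[C@H](O[Si](C)(C)C(C)(C)C)c2ccc(OCc3ccccc3)c(OCc3ccccc3)c2)c(O[Si](C(C)C)(C(C)C)C(C)C)c1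
A6 | alternative 3 | 6-[1-{(2S)-2-[4-(benzyloxy)phenyl]-4-oxo-3,4-dihydro-2H-pyran-6-yl}-3-[3,4-bis(benzyloxy)phenyl]-3-[(tert-butyldimethylsilyl)oxy]-2-vinylpropyl]-2,2-dimethyl-4H-1,3-dioxin-4-one (side-chain centres as in A7, methine between the two rings unassigned) | CC1(C)OC(=CC(=O)O1)C([C@@H](C=C)[C@H](O[Si](C)(C)C(C)(C)C)c1ccc(OCc2ccccc2)c(OCc2ccccc2)c1)C1=CC(=O)C[C@@H](c2ccc(OCc3ccccc3)cc2)O1
A7 | alternative 3 | (2S)-8-{(1S,2R)-1-[3,4-bis(benzyloxy)phenyl]-1-[(tert-butyldimethylsilyl)oxy]but-3-en-2-yl}-2-[4-(benzyloxy)phenyl]-5,7-dihydroxychroman-4-one | O=C1C[C@@H](c2ccc(OCc3ccccc3)cc2)Oc2c1c(O)cc(O)c2[C@@H](C=C)[C@H](O[Si](C)(C)C(C)(C)C)c1ccc(OCc2ccccc2)c(OCc2ccccc2)c1
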